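**Plan**

- Rings: A = methyl benzoate ring, B = trioxygenated ring on C2, C = 2,6-dihydroxy-4-methylphenyl ring on C3, D = benzo ring of the inden-1-one (C1 = carbonyl carbon).
- Enabling feature: C3 carries rings C and D, so it can be a doubly benzylic CH2. C2 can be the remote carbonyl of a 1,2-diketone whose other carbonyl (C1) sits on ring D ortho to that CH2, so bond C2–C3 can close by light-induced hydrogen transfer and biradical coupling.
- Cuts, in retrosynthetic order: the five O-acetyl groups; C2=C3 (back to a tertiary alcohol at C2); C2–C3; both C=O of the diketone (back to a diarylalkyne); ring D–C(sp) (Sonogashira); ring C–CH2 (aryllithium plus aldehyde, then deoxygenation); the ring A–O–ring B ether at O–ring B (SNAr on a 2-fluorobenzaldehyde whose formyl group later becomes the ring B hydroxyl).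
- Forward: fragment CD (steps 1–7) and fragment AB (steps 8–13) are joined through an alkyne (step 14) and oxidised to the diketone (step 15). Light then closes the only new ring, the five-membered ring (step 16), followed by dehydration (step 17) and deacetylation (step 18).
- Stereochemistry: the target has no stereocentre. The centres formed at C2 and C3 in step 16 are erased in step 17, and the carbinol centre of 9 is erased in step 6.

Key step: step 16

Remark: racemic compounds and diastereomer mixtures are drawn without configuration because every such centre is destroyed before the target; compounds 1, 3, 13 and 18 are taken as purchasable.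

**Route**

Step 1
Reactants: 1 orcinol
Product: 2 1,3-bis(methoxymethoxy)-5-methylbenzene
Conditions: MOMCl, i-Pr2NEt, CH2Cl2, 0 → 25 °C
Reagents that add atoms: chloromethyl methyl ether, COCCl
Why: Base-mediated O-alkylation of both phenols should give the bis-acetal, whose two oxygens later direct lithiation to the carbon between them.

Step 2
Reactants: 3 1-bromo-3,5-dimethoxybenzene
Product: 5 2-bromo-4,6-dimethoxybenzaldehyde, via iminium salt 4 (not isolated)
Conditions: POCl3, DMF, 0 → 90 °C; then ice-water
Reagents that add atoms: N,N-dimethylformamide, CN(C)C=O; water, O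
Why: Vilsmeier–Haack formylation should take place para to one methoxy group and ortho to the other (next to bromine) and not at the more crowded carbon between the two methoxy groups, as is usual for 3,5-dimethoxyaryl systems.

Step 3
Reactants: 5 2-bromo-4,6-dimethoxybenzaldehyde
Product: 6 2-bromo-6-hydroxy-4-methoxybenzaldehyde
Conditions: BCl3, CH2Cl2, −78 → 0 °C; then H2O
Reagents that add atoms: none
Why: Chelation-controlled ether cleavage should be selective, because BCl3 bound to the formyl oxygen activates only the ortho methoxy group and leaves the para one intact.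

Step 4
Reactants: 6 2-bromo-6-hydroxy-4-methoxybenzaldehyde
Product: 7 2-bromo-4-methoxy-6-(methoxymethoxy)benzaldehyde
Conditions: MOMCl, i-Pr2NEt, CH2Cl2, 0 → 40 °C
Reagents that add atoms: chloromethyl methyl ether, COCCl
Why: O-Alkylation masks the acidic phenol so that the aldehyde can accept an aryllithium in the next step.

Step 5
Reactants: 2 1,3-bis(methoxymethoxy)-5-methylbenzene; 7 2-bromo-4-methoxy-6-(methoxymethoxy)benzaldehyde
Product: 9 rac-[2-bromo-4-methoxy-6-(methoxymethoxy)phenyl][2,6-bis(methoxymethoxy)-4-methylphenyl]methanol, via aryllithium 8 (not isolated)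
Conditions: 2 (slight excess), n-BuLi, THF, 0 °C; then 7, −78 → 0 °C; H2O
Reagents that add atoms: none
Why: Directed ortho-metalation between the two acetal oxygens followed by 1,2-addition to the aldehyde should outrun bromine–lithium exchange at −78 °C; the carbinol centre is racemic and is removed in step 6.

Step 6
Reactants: 9 rac-diaryl carbinol
Product: 11 2-[(2-bromo-6-hydroxy-4-methoxyphenyl)methyl]-5-methylbenzene-1,3-diol, via tris-MOM diarylmethane 10 (not isolated)
Conditions: Et3SiH, CF3CO2H, CH2Cl2, −20 → 0 °C; then HCl, MeOH, 40 °C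
Reagents that add atoms: none
Why: Ionic hydrogenation should proceed through a diarylmethyl cation stabilised by ortho and para oxygens and trapped by the silane, after which acid methanolysis removes the three acetals as dimethoxymethane.

Step 7
Reactants: 11 2-[(2-bromo-6-hydroxy-4-methoxyphenyl)methyl]-5-methylbenzene-1,3-diol
Product: 12 2-[(2-acetoxy-6-bromo-4-methoxyphenyl)methyl]-5-methyl-1,3-phenylene diacetate
Conditions: Ac2O, pyridine, DMAP (cat.), CH2Cl2, 0 → 25 °C
Reagents that add atoms: acetic anhydride, CC(=O)OC(C)=O
Why: DMAP-catalysed acylation should esterify all three phenols, giving the light-inert protecting groups needed for step 16.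

Step 8
Reactants: 13 2,6-dibromo-4-methoxyaniline
Product: 15 1,3-dibromo-2-fluoro-5-methoxybenzene, via diazonium tetrafluoroborate 14 (not isolated)
Conditions: NOBF4, CH2Cl2, 0 °C; solvent exchange to 1,2-dichlorobenzene, 130 °C
Reagents that add atoms: nitrosonium tetrafluoroborate, N#[O+].F[B-](F)(F)F
Why: In this Balz–Schiemann reaction the nitrosonium salt should diazotise the weakly basic, hindered aniline, and heating the diazonium tetrafluoroborate expels N2 with fluoride transfer from BF4−.

Step 9
Reactants: 15 1,3-dibromo-2-fluoro-5-methoxybenzene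
Product: 17 3-bromo-2-fluoro-5-methoxybenzaldehyde, via arylmagnesium chloride 16 (not isolated)
Conditions: i-PrMgCl·LiCl, THF, −20 °C; DMF, −20 → 20 °C; aq. HCl
Reagents that add atoms: N,N-dimethylformamide, CN(C)C=O
Why: Bromine–magnesium exchange on the symmetric dibromide (accelerated by the ortho fluorine, and self-limiting after one exchange) followed by formylation with DMF should give a single aldehyde.

Step 10
Reactants: 17 3-bromo-2-fluoro-5-methoxybenzaldehyde; 18 methyl 2,6-dihydroxy-4-methylbenzoate
Product: 19 methyl 2-(2-bromo-6-formyl-4-methoxyphenoxy)-6-hydroxy-4-methylbenzoate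
Conditions: K2CO3, DMF, 90 °C (18 in excess)
Reagents that add atoms: none
Why: SNAr should displace the fluoride, which is activated by the ortho formyl group and the flanking bromine, with the phenoxide of 18; the excess of the symmetric diol suppresses double arylation.

Step 11
Reactants: 19 methyl 2-(2-bromo-6-formyl-4-methoxyphenoxy)-6-hydroxy-4-methylbenzoate
Product: 20 methyl 2-{2-formyl-4-methoxy-6-[(trimethylsilyl)ethynyl]phenoxy}-6-hydroxy-4-methylbenzoate
Conditions: Me3SiC≡CH, PdCl2(PPh3)2 (cat.), CuI (cat.), Et3N, THF, 60 °C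
Reagents that add atoms: ethynyltrimethylsilane, C#C[Si](C)(C)C
Why: Sonogashira coupling of the aryl bromide should tolerate the aldehyde and the hydrogen-bonded salicylate phenol and installs the two carbons that become C1 and C2.

Step 12
Reactants: 20 methyl 2-{2-formyl-4-methoxy-6-[(trimethylsilyl)ethynyl]phenoxy}-6-hydroxy-4-methylbenzoate
Product: 22 methyl 2-(2-ethynyl-6-hydroxy-4-methoxyphenoxy)-6-hydroxy-4-methylbenzoate, via aryl formate 21 (not isolated)
Conditions: mCPBA, CH2Cl2, 0 → 25 °C; then K2CO3, MeOH, 25 °C
Reagents that add atoms: 3-chloroperoxybenzoic acid, O=C(OO)c1cccc(Cl)c1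
Why: In this Baeyer–Villiger (Dakin-type) oxidation the ortho aryloxy group should favour aryl over hydride migration, and methanolysis then cleaves both the formate and the C–Si bond in one operation.

Step 13
Reactants: 22 methyl 2-(2-ethynyl-6-hydroxy-4-methoxyphenoxy)-6-hydroxy-4-methylbenzoate
Product: 23 methyl 2-acetoxy-6-(2-acetoxy-6-ethynyl-4-methoxyphenoxy)-4-methylbenzoate
Conditions: Ac2O, pyridine, DMAP (cat.), CH2Cl2, 0 → 25 °C
Reagents that add atoms: acetic anhydride, CC(=O)OC(C)=O
Why: DMAP-catalysed acylation should esterify both phenols, including the hydrogen-bonded one on ring A, without touching the terminal alkyne.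

Step 14
Reactants: 12 ring CD bromide triacetate; 23 ring AB alkyne diacetate
Product: 24 methyl 2-acetoxy-6-{2-acetoxy-6-[(3-acetoxy-2-{[2,6-bis(acetyloxy)-4-methylphenyl]methyl}-5-methoxyphenyl)ethynyl]-4-methoxyphenoxy}-4-methylbenzoate
Conditions: PdCl2(PhCN)2 (cat.), [HP(t-Bu)3]BF4 (cat.), CuI (cat.), i-Pr2NH, 1,4-dioxane, 25 → 45 °C
Reagents that add atoms: none
Why: Sonogashira coupling with the bulky, electron-rich phosphine should let zerovalent palladium insert into the hindered, electron-rich C–Br bond near room temperature, where the hindered secondary amine leaves the aryl acetates intact.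

Step 15
Reactants: 24 diarylalkyne pentaacetate
Product: 25 methyl 2-acetoxy-6-{2-acetoxy-6-[2-(3-acetoxy-2-{[2,6-bis(acetyloxy)-4-methylphenyl]methyl}-5-methoxyphenyl)-2-oxoacetyl]-4-methoxyphenoxy}-4-methylbenzoate (benzil pentaacetate)
Conditions: PdCl2 (10 mol%), DMSO, 120 °C
Reagents that add atoms: dimethyl sulfoxide, CS(C)=O
Why: Wacker-type oxidation of the diarylalkyne, with DMSO as oxygen donor at the divalent palladium–alkyne complex, should give the 1,2-diketone under neutral conditions that spare the acetates.

Step 16
Reactants: 25 benzil pentaacetate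
Product: 26 4-acetoxy-3-[2,6-bis(acetyloxy)-4-methylphenyl]-2-hydroxy-6-methoxy-2-{3-acetoxy-2-[3-acetoxy-2-(methoxycarbonyl)-5-methylphenoxy]-5-methoxyphenyl}indan-1-one (mixture of cis and trans diastereomers, each racemic)
Conditions: hν (405–420 nm LEDs), degassed benzene, 0.01 M, 20 °C
Reagents that add atoms: none
Why: Excitation into the n,π* band of the 1,2-diketone, at wavelengths the aryl acetates do not absorb, should populate the triplet, which takes a hydrogen atom from the methylene between rings C and D (either the remote carbonyl oxygen through a seven-membered transition state, or the ring D carbonyl oxygen through a six-membered one followed by tautomerisation of the photoenol) to give a biradical with spin on C2 and C3. Coupling of these two centres forms bond C2–C3 and closes the five-membered ring by 1,5-biradical recombination, which returns the ring D carbonyl as C1 and leaves a tertiary alcohol on C2. The closest known reaction type is the photocyclisation of 1-(ortho-alkylphenyl)-1,2-diketones to 2-hydroxyindan-1-ones, a homologue of the Norrish–Yang closure. The centres at C2 and C3 are set by substrate control alone (the two aryl groups should prefer to be trans), and no selectivity is needed because step 17 destroys both. What the step needs is site selectivity in the hydrogen transfer and five- over four-membered closure: the diarylmethane C–H bonds are the weakest and the only sp3 C–H bonds within reach of the diketone, the acetates remove phenolic O–H quenchers and offer no activated O–CH hydrogens, and the strained benzocyclobutenol is disfavoured. A radical coupling is also less sensitive than a polar addition to the crowding by ortho substituents around both carbons.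

Step 17
Reactants: 26 hydroxyindanone pentaacetate
Product: 27 4-acetoxy-3-[2,6-bis(acetyloxy)-4-methylphenyl]-6-methoxy-2-{3-acetoxy-2-[3-acetoxy-2-(methoxycarbonyl)-5-methylphenoxy]-5-methoxyphenyl}inden-1-one (Ascomindone B pentaacetate)
Conditions: TsOH·H2O (cat.), toluene, 4 Å molecular sieves, 80 °C
Reagents that add atoms: none
Why: Acid-catalysed E1 dehydration (ionisation at benzylic C2 or hydride shift from doubly benzylic C3, then proton loss) should take both diastereomers to the same conjugated 2,3-diarylindenone.

Step 18
Reactants: 27 Ascomindone B pentaacetate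
Product: 28 Ascomindone B
Conditions: K2CO3, MeOH (degassed), 0 → 25 °C; then dilute HCl
Reagents that add atoms: none
Why: Base-catalysed transesterification should strip the five aryl acetates as methyl acetate, while the methyl ester is degenerate in methanol and the diaryl ether, methyl ethers and indenone are inert.

**Compound list**

1 | orcinol (5-methylbenzene-1,3-diol) | Cc1cc(O)cc(O)c1 | starting material
2 | 1,3-bis(methoxymethoxy)-5-methylbenzene | COCOc1cc(C)cc(OCOC)c1 | intermediate
3 | 1-bromo-3,5-dimethoxybenzene | COc1cc(Br)cc(OC)c1 | starting material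
4 | (2-bromo-4,6-dimethoxybenzylidene)dimethyliminium chloride | COc1cc(Br)c(C=[N+](C)C)c(OC)c1.[Cl-] | intermediate
5 | 2-bromo-4,6-dimethoxybenzaldehyde | COc1cc(Br)c(C=O)c(OC)c1 | intermediate
6 | 2-bromo-6-hydroxy-4-methoxybenzaldehyde | COc1cc(O)c(C=O)c(Br)c1 | intermediate
7 | 2-bromo-4-methoxy-6-(methoxymethoxy)benzaldehyde | COCOc1cc(OC)cc(Br)c1C=O | intermediate
8 | [2,6-bis(methoxymethoxy)-4-methylphenyl]lithium | [Li]c1c(OCOC)cc(C)cc1OCOC | intermediate
9 | rac-[2-bromo-4-methoxy-6-(methoxymethoxy)phenyl][2,6-bis(methoxymethoxy)-4-methylphenyl]methanol | COCOc1cc(OC)cc(Br)c1C(O)c1c(OCOC)cc(C)cc1OCOC | intermediate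
10 | 1-bromo-2-{[2,6-bis(methoxymethoxy)-4-methylphenyl]methyl}-5-methoxy-3-(methoxymethoxy)benzene | COCOc1cc(OC)cc(Br)c1Cc1c(OCOC)cc(C)cc1OCOC | intermediate
11 | 2-[(2-bromo-6-hydroxy-4-methoxyphenyl)methyl]-5-methylbenzene-1,3-diol | COc1cc(O)c(Cc2c(O)cc(C)cc2O)c(Br)c1 | intermediate
12 | 2-[(2-acetoxy-6-bromo-4-methoxyphenyl)methyl]-5-methyl-1,3-phenylene diacetate | COc1cc(OC(C)=O)c(Cc2c(OC(C)=O)cc(C)cc2OC(C)=O)c(Br)c1 | intermediate
13 | 2,6-dibromo-4-methoxyaniline | COc1cc(Br)c(N)c(Br)c1 | starting material
14 | 2,6-dibromo-4-methoxybenzenediazonium tetrafluoroborate | COc1cc(Br)c([N+]#N)c(Br)c1.F[B-](F)(F)F | intermediate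
15 | 1,3-dibromo-2-fluoro-5-methoxybenzene | COc1cc(Br)c(F)c(Br)c1 | intermediate
16 | (3-bromo-2-fluoro-5-methoxyphenyl)magnesium chloride | COc1cc(Br)c(F)c([Mg]Cl)c1 | intermediate
17 | 3-bromo-2-fluoro-5-methoxybenzaldehyde | COc1cc(Br)c(F)c(C=O)c1 | intermediate
18 | methyl 2,6-dihydroxy-4-methylbenzoate | COC(=O)c1c(O)cc(C)cc1O | starting material
19 | methyl 2-(2-bromo-6-formyl-4-methoxyphenoxy)-6-hydroxy-4-methylbenzoate | COC(=O)c1c(O)cc(C)cc1Oc1c(Br)cc(OC)cc1C=O | intermediate
20 | methyl 2-{2-formyl-4-methoxy-6-[(trimethylsilyl)ethynyl]phenoxy}-6-hydroxy-4-methylbenzoate | COC(=O)c1c(O)cc(C)cc1Oc1c(C#C[Si](C)(C)C)cc(OC)cc1C=O | intermediate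
21 | methyl 2-{2-(formyloxy)-4-methoxy-6-[(trimethylsilyl)ethynyl]phenoxy}-6-hydroxy-4-methylbenzoate | COC(=O)c1c(O)cc(C)cc1Oc1c(C#C[Si](C)(C)C)cc(OC)cc1OC=O | intermediate
22 | methyl 2-(2-ethynyl-6-hydroxy-4-methoxyphenoxy)-6-hydroxy-4-methylbenzoate | COC(=O)c1c(O)cc(C)cc1Oc1c(C#C)cc(OC)cc1O | intermediate
23 | methyl 2-acetoxy-6-(2-acetoxy-6-ethynyl-4-methoxyphenoxy)-4-methylbenzoate | COC(=O)c1c(OC(C)=O)cc(C)cc1Oc1c(C#C)cc(OC)cc1OC(C)=O | intermediate
24 | diarylalkyne pentaacetate (ring B–C≡C–ring D, ring C benzyl group ortho on ring D) | COC(=O)c1c(OC(C)=O)cc(C)cc1Oc1c(C#Cc2cc(OC)cc(OC(C)=O)c2Cc2c(OC(C)=O)cc(C)cc2OC(C)=O)cc(OC)cc1OC(C)=O | intermediate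
25 | benzil pentaacetate (ring D–CO–CO–ring B, ring C benzyl group ortho on ring D) | O=C(C(=O)c1cc(OC)cc(OC(C)=O)c1Cc1c(OC(C)=O)cc(C)cc1OC(C)=O)c1cc(OC)cc(OC(C)=O)c1Oc1cc(C)cc(OC(C)=O)c1C(=O)OC | intermediate
26 | 4-acetoxy-2-hydroxy-6-methoxy-2-(ring B–ring A aryl)-3-(ring C aryl)indan-1-one pentaacetate, cis/trans mixture, racemic | O=C1c2cc(OC)cc(OC(C)=O)c2C(c2c(OC(C)=O)cc(C)cc2OC(C)=O)C1(O)c1cc(OC)cc(OC(C)=O)c1Oc1cc(C)cc(OC(C)=O)c1C(=O)OC | intermediate
27 | Ascomindone B pentaacetate | COC(=O)c1c(OC(C)=O)cc(C)cc1Oc1c(OC(C)=O)cc(OC)cc1C1=C(c2c(OC(C)=O)cc(C)cc2OC(C)=O)c2c(OC(C)=O)cc(OC)cc2C1=O | intermediate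
28 | Ascomindone B | COC(=O)c1c(O)cc(C)cc1Oc1c(O)cc(OC)cc1C1=C(c2c(O)cc(C)cc2O)c2c(O)cc(OC)cc2C1=O | target

**Step count and risks**

Total step count: 18. Longest linear sequence: 11 steps (3 → 28 through steps 2–7 and 14–18; equally 13 → 28 through steps 8–13 and 14–18).

Steps most likely to fail:

1. Step 16. The excited diketone may decay unproductively: the hydrogen transfer can reverse (photoenol returning to the diketone), or charge-transfer quenching by the oxygenated rings can outpace ring closure, and long irradiation then invites α-cleavage. Fallback: the same C2–C3 bond is closed by a polar organometallic route from 25. Wohl–Ziegler bromination of the diarylmethane carbon (NBS, AIBN, PhCF3, 80 °C) would give the diarylmethyl bromide F1. Zinc insertion (Zn dust, LiCl, THF, 25 °C) would then generate a benzylic zinc reagent that adds to the nearer carbonyl of the activated 1,2-diketone in a Barbier-type five-membered closure. This returns to the route at 26.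

2. Step 15. Oxygen transfer to the doubly ortho-substituted alkyne may be slow, so that thermal loss of acetyl groups or palladium-induced cyclisation of the alkyne onto ring A competes at the temperature required. Fallback: the two oxygens are introduced by dihydroxylation from 24. Partial hydrogenation (H2, Pd/CaCO3 poisoned with Pb(OAc)2, quinoline, EtOAc) would give the Z-stilbene F2. Catalytic dihydroxylation (OsO4 cat., N-methylmorpholine N-oxide, acetone/H2O) would give the erythro diol F3. Double oxidation with 2-iodoxybenzoic acid in DMSO, which does not cleave 1,2-diols, comes back to 25.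

3. Step 14. Oxidative addition into the hindered, electron-rich C–Br bond of 12 may be slow, so that copper-mediated dimerisation of 23 and aminolysis of acetates take over. Fallback: the fragments are joined before acetylation. The free phenols 11 and 22, which tolerate hot amine, would be coupled under forcing Sonogashira conditions (PdCl2(PPh3)2, CuI, Et3N, DMF, 80 °C) to the pentahydroxy diarylalkyne F4. Peracetylation (Ac2O, pyridine, DMAP) rejoins the route at 24.

**Further compounds**

F1 | step 16 | diarylmethyl bromide of benzil pentaacetate 25 (racemic) | O=C(C(=O)c1cc(OC)cc(OC(C)=O)c1C(Br)c1c(OC(C)=O)cc(C)cc1OC(C)=O)c1cc(OC)cc(OC(C)=O)c1Oc1cc(C)cc(OC(C)=O)c1C(=O)OC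
F2 | step 15 | Z-stilbene pentaacetate (ring B–CH=CH–ring D) | COC(=O)c1c(OC(C)=O)cc(C)cc1Oc1c(/C=C\c2cc(OC)cc(OC(C)=O)c2Cc2c(OC(C)=O)cc(C)cc2OC(C)=O)cc(OC)cc1OC(C)=O
F3 | step 15 | erythro-1,2-diol pentaacetate (racemic, one enantiomer drawn) | COC(=O)c1c(OC(C)=O)cc(C)cc1Oc1c([C@@H](O)[C@@H](O)c2cc(OC)cc(OC(C)=O)c2Cc2c(OC(C)=O)cc(C)cc2OC(C)=O)cc(OC)cc1OC(C)=O
F4 | step 14 | pentahydroxy diarylalkyne (24 without its five acetyl groups) | COC(=O)c1c(O)cc(C)cc1Oc1c(C#Cc2cc(OC)cc(O)c2Cc2c(O)cc(C)cc2O)cc(OC)cc1O
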